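**Retrosynthetic overview**
- Ring C (the pyranone) is opened at O1–C2 and C3–C(=O)(B ring), giving a 2-benzoyloxy-1,3-diketone. The diketone comes from Baker–Venkataraman-type acylation of an A-ring acetophenone with a B-ring acid chloride; the C3 oxygen is added afterwards by benzoyloxylation of the diketone.
- A ring: the 8-(1,1-dimethylallyl) group comes from aromatic Claisen rearrangement of the 4-O-prenyl ether of 2,4,6-trihydroxyacetophenone. The only phenol left free (next to that group) becomes O1.
- B ring: the 2'-prenyl group is attached by Stille coupling at an aryl bromide.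
- The strategy rests on the 2,2-dimethyl-3,4-dihydro-2H-pyran ring fused to ring B at C3'–C4' (O on C4', ArCH2 on C3'). It is the oxa-[4+2] adduct of an anodically generated o-quinone methide (C4'=O, C3'=CH2) with isobutene.
- Order of ring formation: dihydropyran on ring B (step 4), then ring C (step 13); ring A is bought.

Key step: step 4

Remark on the chemistry: the target has no stereogenic centre and no stereogenic double bond, so no stereocontrol is needed. The one stereocentre that appears on the way (C2 of diketone 21, racemic) is removed in step 13.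

**Route**

Step 1
Reactants: 1 6-bromovanillin
Product: 2 2-bromo-4-hydroxy-5-methoxybenzoic acid
Conditions: NaClO2, NaH2PO4, 2-methylbut-2-ene (excess), t-BuOH/H2O, rt
Reagents that add atoms: sodium chlorite, [Na+].[O-]Cl=O
Why: Pinnick oxidation converts the aryl aldehyde into the acid under buffered conditions that leave the phenol, the methyl ether and the bromide alone, the alkene scavenger removing hypochlorous acid before it can chlorinate the free position ortho to the hydroxyl.

Step 2
Reactants: 2 2-bromo-4-hydroxy-5-methoxybenzoic acid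
Product: 3 methyl 2-bromo-4-hydroxy-5-methoxybenzoate
Conditions: MeOH, H2SO4 (cat.), reflux
Reagents that add atoms: methanol, CO
Why: Fischer esterification of a benzoic acid with only one ortho substituent should proceed normally and leaves the phenol free for the next step.

Step 3
Reactants: 3 methyl 2-bromo-4-hydroxy-5-methoxybenzoate; 4 thiophenol
Product: 6 methyl 2-bromo-4-hydroxy-5-methoxy-3-[(phenylsulfanyl)methyl]benzoate, via Mannich base 5 (not isolated)
Conditions: (CH2O)n, morpholine, EtOH, 80 °C; concentrate; then PhSH, toluene, 110 °C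
Reagents that add atoms: formaldehyde (as paraformaldehyde), C=O
Why: The phenol Mannich reaction aminomethylates the only free position ortho to the hydroxyl (C3, between OH and Br), and heating the Mannich base with thiophenol exchanges the amine for the thiol by retro-Mannich elimination and thia-Michael addition, a known amine–thiol exchange of phenolic Mannich bases.

Step 4
Reactants: 6 methyl 2-bromo-4-hydroxy-5-methoxy-3-[(phenylsulfanyl)methyl]benzoate; 7 isobutene
Product: 9 methyl 5-bromo-8-methoxy-2,2-dimethylchroman-6-carboxylate, via o-quinone methide 8 (not isolated)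
Conditions: undivided cell, glassy-carbon anode, Pt cathode, 1.0 M LiClO4 in MeNO2, AcOH (2 equiv), isobutene (large excess, condensed in), ca. 1.3 V vs Ag/AgCl, 0 °C, closed cell
Reagents that add atoms: none
Why: Anodic one-electron oxidation of the aryl benzyl sulfide gives a sulfur radical cation whose benzylic C–S bond fragments (the PhS fragment ends as diphenyl disulfide), and loss of the phenolic proton leaves o-quinone methide 8 (C4=O, C3=CH2), which the strongly polar, non-nucleophilic LiClO4–MeNO2 medium keeps alive long enough to be trapped. Isobutene then reacts as the electron-rich 2π partner of an inverse-electron-demand oxa-[4+2] cycloaddition, its CH2 terminus bonding to the exocyclic methylene (ArCH2–CH2) and the carbonyl oxygen closing on the carbon that becomes C(CH3)2, so the one new ring, the dihydropyran, is closed in cycloaddition mode (six-membered, strongly asynchronous, C–C bond leading) with rearomatisation of the benzene ring as driving force. The closest known reaction type is the electrochemical generation of o-quinone methides from o-(phenylthiomethyl)phenols in this electrolyte with [4+2] capture by unactivated alkenes to give chromans. No stereocentre is formed. The step needs regioselectivity (oxygen to the tertiary carbon), secured by the polarity match between the electrophilic methylene of 8 and the nucleophilic CH2 of isobutene with positive charge building up at the tertiary carbon, and chemoselectivity for cross-capture over self-condensation of 8, secured by the large excess of alkene and by the ester- and bromo-substituted, strongly electrophilic quinone methide, whose chroman product is too electron-poor to be oxidised at the potential used. The cycloaddition is run before the 2'-prenyl group exists, because that alkene would capture the quinone methide intramolecularly, and the bromine carried through it is the handle for step 5.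

Step 5
Reactants: 9 methyl 5-bromo-8-methoxy-2,2-dimethylchroman-6-carboxylate
Product: 10 methyl 8-methoxy-2,2-dimethyl-5-(3-methylbut-2-en-1-yl)chroman-6-carboxylate
Conditions: tributyl(3-methylbut-2-en-1-yl)stannane, Pd(PPh3)4 (cat.), CsF, DMF, 95 °C
Reagents that add atoms: tributyl(3-methylbut-2-en-1-yl)stannane, CCCC[Sn](CCCC)(CCCC)CC=C(C)C
Why: Stille cross-coupling of the ester-activated aryl bromide with the prenylstannane should give the linear prenyl arene because reductive elimination takes place at the less substituted allyl terminus, and fluoride speeds up transmetalation at the doubly ortho-substituted palladium centre.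

Step 6
Reactants: 10 methyl 8-methoxy-2,2-dimethyl-5-(3-methylbut-2-en-1-yl)chroman-6-carboxylate
Product: 11 8-hydroxy-2,2-dimethyl-5-(3-methylbut-2-en-1-yl)chroman-6-carboxylic acid
Conditions: NaSEt (excess), DMF, 120 °C; aq. HCl work-up
Reagents that add atoms: none
Why: SN2 demethylation by the soft ethanethiolate cleaves both O–CH3 bonds (aryl methyl ether and methyl ester), while the tertiary alkyl aryl ether of the chroman and the prenyl alkene cannot react this way, and the bromide that could undergo SNAr is already gone.

Step 7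
Reactants: 11 8-hydroxy-2,2-dimethyl-5-(3-methylbut-2-en-1-yl)chroman-6-carboxylic acid
Product: 13 2,2-dimethyl-5-(3-methylbut-2-en-1-yl)-8-(prop-2-en-1-yloxy)chroman-6-carboxylic acid, via allyl ester 12 (not isolated)
Conditions: allyl bromide (3 equiv), K2CO3, DMF, 50 °C; then LiOH, THF/MeOH/H2O, 50 °C; aq. HCl work-up
Reagents that add atoms: allyl bromide, C=CCBr
Why: Williamson O-allylation of phenoxide and carboxylate followed by saponification of the allyl ester in the same flask gives the acid with an allyl ether that is stable to the acid and base of the later steps and is removable at the end without acid.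

Step 8
Reactants: 14 2,4,6-trihydroxyacetophenone
Product: 15 1-[2,6-dihydroxy-4-(3-methylbut-2-en-1-yloxy)phenyl]ethanone
Conditions: prenyl bromide (1.0 equiv), K2CO3 (1.1 equiv), acetone, rt
Reagents that add atoms: 1-bromo-3-methylbut-2-ene, CC(C)=CCBr
Why: Williamson etherification is selective for the 4-OH, the only hydroxyl not hydrogen-bonded to the acetyl carbonyl and the most acidic one, and one equivalent of halide with a mild carbonate base keeps the reaction at mono-O-alkylation.

Step 9
Reactants: 15 1-[2,6-dihydroxy-4-(3-methylbut-2-en-1-yloxy)phenyl]ethanone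
Product: 16 1-[2,4,6-trihydroxy-3-(2-methylbut-3-en-2-yl)phenyl]ethanone
Conditions: PhNEt2, 175 °C, Ar, sealed tube, short heating
Reagents that add atoms: none
Why: The aromatic Claisen rearrangement transfers the allyl unit with inversion to an ortho carbon (C3 and C5 are equivalent by symmetry), which gives the 1,1-dimethylallyl group, and because the para carbon carries the acetyl group no para-Claisen–Cope product can aromatise.

Step 10
Reactants: 16 1-[2,4,6-trihydroxy-3-(2-methylbut-3-en-2-yl)phenyl]ethanone
Product: 17 1-[2-hydroxy-3-(2-methylbut-3-en-2-yl)-4,6-bis(prop-2-en-1-yloxy)phenyl]ethanone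
Conditions: allyl bromide (2.1 equiv), K2CO3, acetone, reflux
Reagents that add atoms: allyl bromide, C=CCBr
Why: In this Williamson allylation the non-chelated 4-OH and the less hindered chelated 6-OH should react while the 2-OH, both hydrogen-bonded to the carbonyl and flanked by the tertiary alkyl group, stays free, which fixes the oxygen that becomes O1 and so places the dimethylallyl group at C8 (regiochemistry to be checked by HMBC/NOE before going on).

Step 11
Reactants: 13 2,2-dimethyl-5-(3-methylbut-2-en-1-yl)-8-(prop-2-en-1-yloxy)chroman-6-carboxylic acid; 17 1-[2-hydroxy-3-(2-methylbut-3-en-2-yl)-4,6-bis(prop-2-en-1-yloxy)phenyl]ethanone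
Product: 20 1-[2-hydroxy-3-(2-methylbut-3-en-2-yl)-4,6-bis(prop-2-en-1-yloxy)phenyl]-3-[2,2-dimethyl-5-(3-methylbut-2-en-1-yl)-8-(prop-2-en-1-yloxy)chroman-6-yl]propane-1,3-dione, via acid chloride 18 (not isolated), via dilithium enolate 19 (not isolated)
Conditions: 13, 1-chloro-N,N,2-trimethylprop-1-en-1-amine, CH2Cl2, 0 °C to rt; separately 17, LiHMDS (3.5 equiv), THF, −78 °C; add 18 at −78 °C, warm to rt; aq. NH4Cl
Reagents that add atoms: none
Why: This is the Baker–Venkataraman union in its direct form, the phenoxide–enolate dianion being acylated at carbon by the acid chloride (any O-aroyl ester formed would undergo the classical Baker–Venkataraman acyl shift under the excess amide base to the same diketone), and the chloroenamine makes the acid chloride without HCl, which protects the prenyl alkene.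

Step 12
Reactants: 20 the 1,3-diketone from step 11
Product: 21 1-[2-hydroxy-3-(2-methylbut-3-en-2-yl)-4,6-bis(prop-2-en-1-yloxy)phenyl]-3-[2,2-dimethyl-5-(3-methylbut-2-en-1-yl)-8-(prop-2-en-1-yloxy)chroman-6-yl]-1,3-dioxopropan-2-yl benzoate (racemic at C2)
Conditions: (PhCO2)2 (1.1 equiv), K2CO3 (1.2 equiv), acetone, 0 °C to rt
Reagents that add atoms: dibenzoyl peroxide, O=C(OOC(=O)c1ccccc1)c1ccccc1
Why: Electrophilic α-benzoyloxylation, in which the enolate of the 1,3-diketone (more acidic than the chelated phenol) attacks the O–O bond of the peroxide, is a known C-oxygenation of 1,3-dicarbonyl compounds and of o-hydroxyaryl diketones on the way to flavonols, it does not touch isolated alkenes, and the new stereocentre is formed as a racemate that step 13 removes.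

Step 13
Reactants: 21 the 2-benzoyloxy-1,3-diketone from step 12
Product: 22 2-[2,2-dimethyl-5-(3-methylbut-2-en-1-yl)-8-(prop-2-en-1-yloxy)chroman-6-yl]-8-(2-methylbut-3-en-2-yl)-4-oxo-5,7-bis(prop-2-en-1-yloxy)-4H-chromen-3-yl benzoate
Conditions: p-TsOH·H2O (cat.), toluene, 4 Å MS, 60 °C
Reagents that add atoms: none
Why: Acid-catalysed cyclodehydration of the o-hydroxyaryl 1,3-diketone (the closing stage of the Baker–Venkataraman flavone synthesis) proceeds by addition of the only free phenol to the B-ring ketone and loss of water from the hemiketal, and because the other ortho oxygen is an acid-stable allyl ether the ring can close only through the oxygen next to the dimethylallyl group.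

Step 14
Reactants: 22 the 3-benzoyloxy tri-O-allyl flavone from step 13
Product: 23 Broussoflavonol E
Conditions: Pd(PPh3)4 (cat.), K2CO3, degassed MeOH, Ar, rt to 40 °C; then aq. citric acid
Reagents that add atoms: none
Why: Palladium(0) ionises the three aryl allyl ethers to π-allyl complexes that methoxide captures (Tsuji–Trost deallylation) while carbonate in methanol transesterifies the enol benzoate in the same flask, and since the C-prenyl and C-(1,1-dimethylallyl) groups have no leaving group and no acid is used, neither alkene is lost or cyclised onto a neighbouring phenol.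

**Compound list**
1 | 6-bromovanillin (2-bromo-4-hydroxy-5-methoxybenzaldehyde) | COc1cc(C=O)c(Br)cc1O | starting material
2 | 2-bromo-4-hydroxy-5-methoxybenzoic acid | COc1cc(C(=O)O)c(Br)cc1O | intermediate
3 | methyl 2-bromo-4-hydroxy-5-methoxybenzoate | COC(=O)c1cc(OC)c(O)cc1Br | intermediate
4 | thiophenol | Sc1ccccc1 | starting material
5 | methyl 2-bromo-4-hydroxy-5-methoxy-3-(morpholin-4-ylmethyl)benzoate (Mannich base, formed in the flask) | COC(=O)c1cc(OC)c(O)c(CN2CCOCC2)c1Br | intermediate
6 | methyl 2-bromo-4-hydroxy-5-methoxy-3-[(phenylsulfanyl)methyl]benzoate | COC(=O)c1cc(OC)c(O)c(CSc2ccccc2)c1Br | intermediate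
7 | isobutene (2-methylpropene) | C=C(C)C | starting material
8 | methyl 2-bromo-5-methoxy-3-methylidene-4-oxocyclohexa-1,5-diene-1-carboxylate (o-quinone methide, formed in the flask) | COC(=O)C1=C(Br)C(=C)C(=O)C(OC)=C1 | intermediate
9 | methyl 5-bromo-8-methoxy-2,2-dimethylchroman-6-carboxylate | COC(=O)c1cc(OC)c2OC(C)(C)CCc2c1Br | intermediate
10 | methyl 8-methoxy-2,2-dimethyl-5-(3-methylbut-2-en-1-yl)chroman-6-carboxylate | COC(=O)c1cc(OC)c2OC(C)(C)CCc2c1CC=C(C)C | intermediate
11 | 8-hydroxy-2,2-dimethyl-5-(3-methylbut-2-en-1-yl)chroman-6-carboxylic acid | OC(=O)c1cc(O)c2OC(C)(C)CCc2c1CC=C(C)C | intermediate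
12 | prop-2-en-1-yl 2,2-dimethyl-5-(3-methylbut-2-en-1-yl)-8-(prop-2-en-1-yloxy)chroman-6-carboxylate (formed in the flask) | C=CCOC(=O)c1cc(OCC=C)c2OC(C)(C)CCc2c1CC=C(C)C | intermediate
13 | 2,2-dimethyl-5-(3-methylbut-2-en-1-yl)-8-(prop-2-en-1-yloxy)chroman-6-carboxylic acid | OC(=O)c1cc(OCC=C)c2OC(C)(C)CCc2c1CC=C(C)C | intermediate
14 | 2,4,6-trihydroxyacetophenone | CC(=O)c1c(O)cc(O)cc1O | starting material
15 | 1-[2,6-dihydroxy-4-(3-methylbut-2-en-1-yloxy)phenyl]ethanone | CC(=O)c1c(O)cc(OCC=C(C)C)cc1O | intermediate
16 | 1-[2,4,6-trihydroxy-3-(2-methylbut-3-en-2-yl)phenyl]ethanone | CC(=O)c1c(O)cc(O)c(C(C)(C)C=C)c1O | intermediate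
17 | 1-[2-hydroxy-3-(2-methylbut-3-en-2-yl)-4,6-bis(prop-2-en-1-yloxy)phenyl]ethanone | CC(=O)c1c(OCC=C)cc(OCC=C)c(C(C)(C)C=C)c1O | intermediate
18 | 2,2-dimethyl-5-(3-methylbut-2-en-1-yl)-8-(prop-2-en-1-yloxy)chroman-6-carbonyl chloride (formed in the flask) | ClC(=O)c1cc(OCC=C)c2OC(C)(C)CCc2c1CC=C(C)C | intermediate
19 | dilithium 2-(1-oxidoethenyl)-6-(2-methylbut-3-en-2-yl)-3,5-bis(prop-2-en-1-yloxy)phenolate (formed in the flask) | [Li+].[Li+].C=C([O-])c1c(OCC=C)cc(OCC=C)c(C(C)(C)C=C)c1[O-] | intermediate
20 | 1-[2-hydroxy-3-(2-methylbut-3-en-2-yl)-4,6-bis(prop-2-en-1-yloxy)phenyl]-3-[2,2-dimethyl-5-(3-methylbut-2-en-1-yl)-8-(prop-2-en-1-yloxy)chroman-6-yl]propane-1,3-dione | O=C(CC(=O)c1cc(OCC=C)c2OC(C)(C)CCc2c1CC=C(C)C)c1c(OCC=C)cc(OCC=C)c(C(C)(C)C=C)c1O | intermediate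
21 | 2-benzoyloxy derivative of diketone 20 (racemic at C2) | O=C(C(OC(=O)c1ccccc1)C(=O)c1cc(OCC=C)c2OC(C)(C)CCc2c1CC=C(C)C)c1c(OCC=C)cc(OCC=C)c(C(C)(C)C=C)c1O | intermediate
22 | 2-[2,2-dimethyl-5-(3-methylbut-2-en-1-yl)-8-(prop-2-en-1-yloxy)chroman-6-yl]-8-(2-methylbut-3-en-2-yl)-4-oxo-5,7-bis(prop-2-en-1-yloxy)-4H-chromen-3-yl benzoate | C=CC(C)(C)c1c(OCC=C)cc(OCC=C)c2c(=O)c(OC(=O)c3ccccc3)c(-c3cc(OCC=C)c4c(c3CC=C(C)C)CCC(C)(C)O4)oc12 | intermediate
23 | Broussoflavonol E | C=CC(C)(C)c1c(O)cc(O)c2c(=O)c(O)c(-c3cc(O)c4c(c3CC=C(C)C)CCC(C)(C)O4)oc12 | target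

**Step count and risks**

Total step count: 14. Longest linear sequence: 11 steps (steps 1–7, then 11–14); the A-ring branch is steps 8–10.

Steps most likely to fail:

1. Step 4. The quinone methide may oligomerise, or be captured by water or liberated thiol, faster than it meets the gaseous alkene. Acid generated at the anode may also oligomerise isobutene and use up the trap, and fragmentation of the sulfide radical cation may be slow on this hindered, electron-poor ring. Fallback, from 3 back to 9: O-alkylate phenol 3 with 3-chloro-3-methylbut-1-yne (DBU, cat. CuCl2, MeCN, 0 °C) to methyl 2-bromo-5-methoxy-4-[(2-methylbut-3-yn-2-yl)oxy]benzoate F1. Heat this in PhNEt2 at about 170 °C: propargyl Claisen rearrangement, 1,5-hydrogen shift and oxa-6π electrocyclisation, with closure possible only at the free ortho carbon, should give methyl 5-bromo-8-methoxy-2,2-dimethyl-2H-chromene-6-carboxylate F2. Reduce its C3=C4 bond with diimide (TsNHNH2, NaOAc, aq. THF, reflux), which does not touch the aryl bromide, to reach 9.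

2. Step 9. At the temperature of the rearrangement the product can isomerise by the ene/retro-ene ("abnormal Claisen") pathway or add a flanking hydroxyl across the new alkene, and the free polyphenol may decompose. Fallback, from 15 back to 16: run the rearrangement in PhNEt2 with butanoic anhydride so that every phenol is acylated as it forms, which blocks both pathways because they need a free ortho hydroxyl. This should give 2-acetyl-4-(2-methylbut-3-en-2-yl)benzene-1,3,5-triyl tributanoate F3, which is methanolysed (K2CO3, MeOH, rt) to 16.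

3. Step 12. The phenoxide may be oxidised or O-benzoylated in competition with the enolate, and the α-acyloxy diketone may undergo base-induced acyl migration or retro-Claisen cleavage. Fallback, from 20 to 23: cyclodehydrate 20 first (p-TsOH cat., toluene, 60 °C) to the flavone 2-[2,2-dimethyl-5-(3-methylbut-2-en-1-yl)-8-(prop-2-en-1-yloxy)chroman-6-yl]-8-(2-methylbut-3-en-2-yl)-5,7-bis(prop-2-en-1-yloxy)-4H-chromen-4-one F4. Lithiate C3 (LDA, THF, −78 °C) and quench with B(OMe)3 to the dimethyl (4-oxo-4H-chromen-3-yl)boronate F5, which is not isolated. Oxidise with H2O2/AcOH to the 3-hydroxyflavone tri-O-allyl ether F6, and deallylate with Pd(PPh3)4, K2CO3, MeOH to 23.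

**Further compounds**
F1 | step 4 | methyl 2-bromo-5-methoxy-4-[(2-methylbut-3-yn-2-yl)oxy]benzoate | COC(=O)c1cc(OC)c(OC(C)(C)C#C)cc1Br
F2 | step 4 | methyl 5-bromo-8-methoxy-2,2-dimethyl-2H-chromene-6-carboxylate | COC(=O)c1cc(OC)c2OC(C)(C)C=Cc2c1Br
F3 | step 9 | 2-acetyl-4-(2-methylbut-3-en-2-yl)benzene-1,3,5-triyl tributanoate | CCCC(=O)Oc1cc(OC(=O)CCC)c(C(C)=O)c(OC(=O)CCC)c1C(C)(C)C=C
F4 | step 12 | 2-[2,2-dimethyl-5-(3-methylbut-2-en-1-yl)-8-(prop-2-en-1-yloxy)chroman-6-yl]-8-(2-methylbut-3-en-2-yl)-5,7-bis(prop-2-en-1-yloxy)-4H-chromen-4-one | C=CC(C)(C)c1c(OCC=C)cc(OCC=C)c2c(=O)cc(-c3cc(OCC=C)c4c(c3CC=C(C)C)CCC(C)(C)O4)oc12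
F5 | step 12 | dimethyl {2-[2,2-dimethyl-5-(3-methylbut-2-en-1-yl)-8-(prop-2-en-1-yloxy)chroman-6-yl]-8-(2-methylbut-3-en-2-yl)-4-oxo-5,7-bis(prop-2-en-1-yloxy)-4H-chromen-3-yl}boronate | C=CC(C)(C)c1c(OCC=C)cc(OCC=C)c2c(=O)c(B(OC)OC)c(-c3cc(OCC=C)c4c(c3CC=C(C)C)CCC(C)(C)O4)oc12
F6 | step 12 | 2-[2,2-dimethyl-5-(3-methylbut-2-en-1-yl)-8-(prop-2-en-1-yloxy)chroman-6-yl]-3-hydroxy-8-(2-methylbut-3-en-2-yl)-5,7-bis(prop-2-en-1-yloxy)-4H-chromen-4-one | C=CC(C)(C)c1c(OCC=C)cc(OCC=C)c2c(=O)c(O)c(-c3cc(OCC=C)c4c(c3CC=C(C)C)CCC(C)(C)O4)oc12
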